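Count the partner. Tuesday's flask is the one asked about, and Wednesday's run is its cooler twin.

| flask | substrate | partner | temperature | remark | time |
|---|---|---|---|---|---|
| Tuesday's | 40 mM | 1.2 equiv | 80 °C | the very flask that is asked about, followed so far |  |
| Wednesday's | 40 mM | 1.2 equiv | 75 °C | run made earlier |  |
| flask | 40 mM | 1.20 equiv | 80 °C |  | 5.0 h |

| run | time / min | target / % |
|---|---|---|
| Tuesday's | 40.0 | 60.5 |
| Tuesday's | 120 | 81.7 |
| Tuesday's | 180 | 82.2 |
| Tuesday's | 300 | 81.4 |
| Wednesday's | 40.0 | 41.7 |
| Wednesday's | 120 | 75.2 |
| Wednesday's | 180 | 76.2 |
| Wednesday's | 300 | 78.4 |

(each reading ± 1 percentage point)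

- theta: at 5.0 h add partner, 100% of the amount charged, then wait 10 h
- beta: at 5.0 h raise the temperature by 25 K, then wait 10 h
- alpha: change nothing and wait 10 h more
- epsilon: at 5.0 h add substrate, 50.0% of the amount charged, then wait 10 h

- what is said of target includes idle adduct
- additions bring no volume worth counting
- candidate steps: substrate <-> open intermediate; partner -> second intermediate; open intermediate + second intermediate -> target; 2 second intermediate -> homo product; partner + target <-> idle adduct

1. target, in percent of the substrate first charged, at 5.0 h
2. what to do for the largest gain in target; "none" if nothing gains more than 2 percentage points (theta / beta / alpha / epsilon / none)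
3. target present, in percent of the substrate first charged, after beta
4. target present, in percent of the substrate first charged, after alpha

Take the main step first. Open intermediate meets second intermediate and gives target, one partner for each substrate. With q equivalents of partner per substrate, the ceiling in Tuesday's flask is the substrate charge, since 1.2 equiv was charged.

Now add the reversible opening. It moves material between substrate and open intermediate and destroys none, so a stalled flask keeps its shortfall in those two forms. Tuesday's flask does stall: from 120 min to 300 min target changes by −0.3 percentage points, against a scatter of 1 point. The plateau y is 81.8%, which leaves a room of 18.2%. Wednesday's run reads 41.7% at 40.0 min, where Tuesday's reads 60.5%, so cooling slows the start. But a plateau with substrate forms still present points to the partner's account, not the clock.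

Now add the homo route. Two second intermediates meet, so its rate goes with the square of second intermediate. At fixed temperature and substrate charge, second intermediate scales roughly with q, so the integrated loss is W = κq² and y = q − κq². Tuesday's plateau gives W = 38.2% of the substrate charge. Hence κ = 0.266, the waste coefficient: partner lost to the homo route per squared equivalent charged. Idle adduct comes last. It counts within target, so it needs no term of its own in this bookkeeping, and whatever it does to the homo route stays lumped inside κ.

This reckoning therefore puts target at 81.8% now. Waiting, heating and extra substrate add no partner, so target stays there. A second charge of partner offers 81.8% by the same formula, more than the room, so theta should fill that room.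

The forecast gave 82% now, theta as best, and slightly more than this reckoning after beta (83.5%) and after alpha (82.5%), holding that “Fresh partner can convert much of the remaining substrate”.

The flask gives 82.1% now and theta as best, with a gain of 18 points, while beta leaves 82.1% and alpha 82.1%.

    substrate ⇌ open intermediate (K = 3.09, k = 5.08 × 10⁻⁴ s⁻¹, Ea = 120 kJ mol⁻¹, ΔH = −37.0 kJ mol⁻¹)
    partner → second intermediate (k = 9.88 × 10⁻⁴ s⁻¹, Ea = 99.0 kJ mol⁻¹)
    open intermediate + second intermediate → target (k = 0.549 M⁻¹ s⁻¹, Ea = 73.0 kJ mol⁻¹)
    2 second intermediate → homo product (k = 0.0649 M⁻¹ s⁻¹, Ea = 62.0 kJ mol⁻¹)
    partner + target ⇌ idle adduct, settled at all times (K = 12.0 M⁻¹, ΔH = 10.0 kJ mol⁻¹)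
    (constants at 80 °C)

At 300 min the flask holds 0% of its partner, the limiting reagent, and 7.57 mM of homo product. Each homo product took two partners, so κ read from it is 0.263, beside 0.266 from the plateau. The homo route is the main reason for the shortfall: the run without it reaches >99.9%, against 82.1%.

For the neighbour charged with 0.720 equiv, q − κq² gives 58.2%. The simulated neighbour holds 61.8%, more target than the square law gives.

Readings and results stem from a simulated flask from invented constants, and the scatter is random.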